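The cyclobutane is disconnected at C3–C4, the one ring bond flanked only by CH2 groups and lying across the ring from the stereocentres C1 and C2. This bond is closed by deleting the nitrogen of a pyrrolidine: the two N-bound methylenes become C3 and C4, and a five-membered ring contracts to the four-membered one in a single operation that leaves C1 and C2 untouched. The substrate is the free-NH dimethyl (3S,4S)-pyrrolidine-3,4-dicarboxylate, whose trans stereocentres come from a stereospecific azomethine ylide cycloaddition to dimethyl fumarate; its esters withstand the oxidant and are afterwards converted into the two bithienylethynyl arms.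

Key step: step 5

Remark: step 3 is expected to give both trans cycloadducts in comparable amounts; only the (3S,4S) isomer 8 is carried on and its (3R,4R) diastereomer (COC(=O)[C@H]1CN([C@H](C)c2ccccc2)C[C@@H]1C(=O)OC) is removed on silica; which of the two separated isomers is 8 would be established by X-ray analysis of a crystalline salt or by comparing the optical rotation of the diester 11 derived from it with that of the known (1R,2R) compound.

Step 1
Reactants: 1 (R)-1-phenylethylamine; 2 (chloromethyl)trimethylsilane
Product: 3 (R)-1-phenyl-N-[(trimethylsilyl)methyl]ethan-1-amine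
Conditions: K2CO3, MeCN, reflux
Reagents that add atoms: none
Why: SN2 N-alkylation of the primary amine at the α-silyl carbon, which is activated toward displacement; the hindered secondary amine formed resists a second alkylation and the benzylic stereocentre is not touched.

Step 2
Reactants: 3 (R)-1-phenyl-N-[(trimethylsilyl)methyl]ethan-1-amine; 4 formaldehyde (37% aqueous)
Product: 5 (R)-N-(methoxymethyl)-1-phenyl-N-[(trimethylsilyl)methyl]ethan-1-amine
Conditions: 37% aq. CH2O, MeOH, 0 °C; then K2CO3, rt
Reagents that add atoms: methanol, CO
Why: Condensation with formaldehyde to the hemiaminal/iminium and trapping by methanol gives the N,O-acetal (a Mannich-type aminomethylation of methanol), with K2CO3 binding water and keeping the medium basic so that the acid-labile acetal survives.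

Step 3
Reactants: 5 (R)-N-(methoxymethyl)-1-phenyl-N-[(trimethylsilyl)methyl]ethan-1-amine; 6 dimethyl fumarate
Product: 8 dimethyl (3S,4S)-1-[(R)-1-phenylethyl]pyrrolidine-3,4-dicarboxylate, via azomethine ylide 7 (not isolated)
Conditions: CF3CO2H (10 mol%), CH2Cl2, 0 °C to rt; then SiO2 chromatography to separate the two trans diastereomers
Reagents that add atoms: none
Why: Acid-triggered loss of the methoxy and silyl groups unmasks the non-stabilised azomethine ylide 7, whose concerted suprafacial 1,3-dipolar (3+2) cycloaddition to the E-alkene fixes C3 and C4 trans by transfer of alkene geometry, while their absolute sense is not steered by the remote N-(1-phenylethyl) group and is secured by chromatographic separation of the two trans diastereomers.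

Step 4
Reactants: 8 dimethyl (3S,4S)-1-[(R)-1-phenylethyl]pyrrolidine-3,4-dicarboxylate
Product: 9 dimethyl (3S,4S)-pyrrolidine-3,4-dicarboxylate
Conditions: H2 (4 bar), Pd(OH)2/C, MeOH, 40 °C; filtered, concentrated below 30 °C and used the same day
Reagents that add atoms: none
Why: Hydrogenolysis of the benzylic C–N bond on Pd(OH)2/C removes the N-substituent as ethylbenzene without touching the esters or the ring stereocentres, and delivers the free secondary amine on which the nitrogen deletion operates.

Step 5
Reactants: 9 dimethyl (3S,4S)-pyrrolidine-3,4-dicarboxylate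
Product: 11 dimethyl (1R,2R)-cyclobutane-1,2-dicarboxylate, via 1,1-diazene 10 (not isolated)
Conditions: PhI(OH)OTs (2.5 equiv, in portions), H2NCO2NH4 (8 equiv), CF3CH2OH (0.02 M), 80 °C; careful evaporation, SiO2 (pentane/Et2O)
Reagents that add atoms: none
Why: Ammonia from the carbamate is oxidised by the trivalent-iodine reagent to an iodonitrene that aminates the ring nitrogen, and a second oxidant equivalent takes the N-amino stage to the 1,1-diazene 10, which at 80 °C expels N2 to a singlet 1,4-diyl, •CH2–CH(CO2Me)–CH(CO2Me)–CH2•, whose two termini couple to the C3–C4 bond. The closest known reactions are the iodonitrene-mediated, stereoretentive contraction of pyrrolidines to cyclobutanes and the classical thermolysis of N-pyrrolidinyl 1,1-diazenes, in which tetramethylene diyls with unsubstituted termini also close to cyclobutanes. The four-membered ring is closed by intramolecular radical–radical recombination of the diyl ends, which are born within bonding distance because both were attached to the same nitrogen atom. No stereocentre is created; C1 and C2 of 11 are the former C3 and C4 of 9, sit beta to nitrogen, never carry spin and therefore keep their trans relationship and absolute configuration (the change of descriptor from S,S to R,R is one of priority only). The step depends on closure outcompeting β-scission of the C1–C2 bond into two molecules of methyl acrylate and bimolecular decay of 10 to a tetrazene; the short lifetime and cisoid birth geometry of the singlet diyl favour closure, while dilution and portionwise oxidant keep 10 scarce. The methyl esters are spectators kept for this step because they tolerate the oxidant, which alkynes or bithiophenes would not.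

Step 6
Reactants: 11 dimethyl (1R,2R)-cyclobutane-1,2-dicarboxylate
Product: 12 [(1R,2R)-cyclobutane-1,2-diyl]dimethanol
Conditions: LiAlH4, THF, 0 °C to rt; H2O/NaOH work-up, salts washed thoroughly with THF
Reagents that add atoms: none
Why: Hydride reduction of both esters by LiAlH4 (ester-to-alcohol reduction) is faster than any enolisation, so C1 and C2 keep their configuration.

Step 7
Reactants: 12 [(1R,2R)-cyclobutane-1,2-diyl]dimethanol
Product: 13 (1R,2R)-cyclobutane-1,2-dicarbaldehyde
Conditions: Dess–Martin periodinane (2.4 equiv), CH2Cl2, 0 °C to rt; diluted with pentane/Et2O, filtered through SiO2, concentrated cold, used crude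
Reagents that add atoms: none
Why: Dess–Martin oxidation proceeds by alkoxy exchange on the pentavalent iodine and intramolecular α-hydrogen abstraction under nearly neutral, water-free conditions, so the enolisable dialdehyde is not epimerised and cannot over-oxidise, and the strain of a trans-fused bicyclic lactol disfavours the lactol-to-lactone side path.

Step 8
Reactants: 13 (1R,2R)-cyclobutane-1,2-dicarbaldehyde
Product: 14 (1R,2R)-1,2-diethynylcyclobutane
Conditions: MeC(O)C(N2)P(O)(OMe)2 (2.6 equiv), K2CO3 (4 equiv), MeOH, 0 °C to rt; pentane extraction, kept as a titrated solution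
Reagents that add atoms: dimethyl (1-diazo-2-oxopropyl)phosphonate, CC(=O)C(=[N+]=[N-])P(=O)(OC)OC
Why: Ohira–Bestmann (Seyferth–Gilbert) homologation: methoxide cleaves the acetyl group to the diazomethylphosphonate anion, which olefinates each aldehyde to a diazoalkene that loses N2 and undergoes 1,2-hydride shift to the terminal alkyne, under carbonate conditions mild enough for the α-stereocentres of the thermodynamically preferred trans dialdehyde.

Step 9
Reactants: 14 (1R,2R)-1,2-diethynylcyclobutane; 15 5-bromo-2,2'-bithiophene (2.3 equiv)
Product: 16 cardopatine
Conditions: PdCl2(PhCN)2 (3 mol%), [HP(t-Bu)3]BF4 (6 mol%), CuI (2 mol%), i-Pr2NH, 1,4-dioxane, rt, degassed, closed vessel, subdued light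
Reagents that add atoms: none
Why: Twofold Sonogashira coupling: zerovalent palladium inserts into the thienyl C–Br bond, the copper acetylide transmetalates and reductive elimination forms each C(sp)–C(sp2) bond, the bulky electron-rich phosphine allowing room temperature so that volatile 14 stays in solution and the propargylic stereocentres, non-acidic toward the amine base, are retained.

Compound list
1 | (R)-1-phenylethylamine | C[C@@H](N)c1ccccc1 | starting material
2 | (chloromethyl)trimethylsilane | C[Si](C)(C)CCl | starting material
3 | (R)-1-phenyl-N-[(trimethylsilyl)methyl]ethan-1-amine | C[C@@H](NC[Si](C)(C)C)c1ccccc1 | intermediate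
4 | formaldehyde | C=O | starting material
5 | (R)-N-(methoxymethyl)-1-phenyl-N-[(trimethylsilyl)methyl]ethan-1-amine | C[C@@H](N(COC)C[Si](C)(C)C)c1ccccc1 | intermediate
6 | dimethyl fumarate | COC(=O)/C=C/C(=O)OC | starting material
7 | azomethine ylide, N-methylidene-N-[(R)-1-phenylethyl]methanaminium methylide (formed in the flask) | C[C@@H]([N+](=C)[CH2-])c1ccccc1 | intermediate
8 | dimethyl (3S,4S)-1-[(R)-1-phenylethyl]pyrrolidine-3,4-dicarboxylate | COC(=O)[C@@H]1CN([C@H](C)c2ccccc2)C[C@H]1C(=O)OC | intermediate
9 | dimethyl (3S,4S)-pyrrolidine-3,4-dicarboxylate | COC(=O)[C@@H]1CNC[C@H]1C(=O)OC | intermediate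
10 | 1,1-diazene (isodiazene) of 9, dimethyl (3S,4S)-1-azanidylidenepyrrolidin-1-ium-3,4-dicarboxylate (formed in the flask) | COC(=O)[C@@H]1C[N+](=[N-])C[C@H]1C(=O)OC | intermediate
11 | dimethyl (1R,2R)-cyclobutane-1,2-dicarboxylate | COC(=O)[C@@H]1CC[C@H]1C(=O)OC | intermediate
12 | [(1R,2R)-cyclobutane-1,2-diyl]dimethanol | OC[C@@H]1CC[C@H]1CO | intermediate
13 | (1R,2R)-cyclobutane-1,2-dicarbaldehyde | O=C[C@@H]1CC[C@H]1C=O | intermediate
14 | (1R,2R)-1,2-diethynylcyclobutane | C#C[C@@H]1CC[C@H]1C#C | intermediate
15 | 5-bromo-2,2'-bithiophene | Brc1ccc(-c2cccs2)s1 | starting material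
16 | cardopatine, 5,5''-[(1R,2R)-cyclobutane-1,2-diyldi(ethyne-2,1-diyl)]di(2,2'-bithiophene) | C(#C[C@@H]1CC[C@H]1C#Cc1ccc(-c2cccs2)s1)c1ccc(-c2cccs2)s1 | target

Total steps: 9. Longest linear sequence: 9 steps (1 to 16); 15 enters in the last step.

Steps most likely to fail

Step 5. The 1,4-diyl may cleave across C1–C2 into two acrylate molecules. Diazene 10 may also be diverted before it loses N2 from two primary carbons, by dimerisation to a tetrazene, tautomerisation to a hydrazone, or dehydrogenation of the amine by the oxidant. The fallback abandons the ring contraction for a classical resolution; it sets out from amine F11, used as resolving base, and comes back at 11. Purchased racemic trans-cyclobutane-1,2-dicarboxylic acid F1 is crystallised with F11 from aqueous ethanol to the less soluble diastereomeric salt, bis(1-phenylethylammonium) (1R,2R)-cyclobutane-1,2-dicarboxylate F2 (the enantiomer of F11 used is the one with which the 1R,2R acid crystallises). Dilute HCl liberates (1R,2R)-cyclobutane-1,2-dicarboxylic acid F3, and Fischer esterification (MeOH, cat. H2SO4, reflux) gives 11. No diyl is involved, and the route continues unchanged from step 6.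

Step 3. The remote N-substituent exerts no useful facial control, and an incomplete separation of two closely similar diastereomers would pass stereochemical impurity down the whole route. The fallback replaces the auxiliary by resolution of enantiomers on a chiral phase; it sets out from 6 and comes back at 9. Compound 6 is treated with purchased N-benzyl-1-methoxy-N-[(trimethylsilyl)methyl]methanamine F4 (CF3CO2H cat., CH2Cl2), which through the N-benzyl azomethine ylide F5 should give racemic dimethyl trans-1-benzylpyrrolidine-3,4-dicarboxylate F6. Preparative chromatography on a chiral stationary phase separates the enantiomers to dimethyl (3S,4S)-1-benzylpyrrolidine-3,4-dicarboxylate F7, and hydrogenolysis (H2, Pd(OH)2/C, MeOH) gives 9.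

Step 8. The low-boiling diyne 14 may be lost by evaporation during isolation, and carbonate in methanol may enolise 13 and leak material into the cis series. The fallback avoids both a free terminal diyne and a basic protic medium; it sets out from 13 and comes back at 16, bypassing 14. Corey–Fuchs olefination (CBr4, PPh3, CH2Cl2, 0 °C) gives the non-volatile (1R,2R)-1,2-bis(2,2-dibromoethenyl)cyclobutane F8. In one flask, n-BuLi (4.2 equiv, THF, −78 °C) converts it into dilithium (1R,2R)-cyclobutane-1,2-diylbis(ethynide) F9, ZnCl2 transmetalates this to bis(chlorozinc) (1R,2R)-cyclobutane-1,2-diylbis(ethynide) F10, and Negishi coupling with 15 (Pd(PPh3)4, THF, rt to 50 °C) gives 16.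

Further compounds
F1 | step 5 | racemic trans-cyclobutane-1,2-dicarboxylic acid (purchased) | OC(=O)[C@@H]1CC[C@H]1C(O)=O.OC(=O)[C@H]1CC[C@@H]1C(O)=O
F2 | step 5 | bis(1-phenylethylammonium) (1R,2R)-cyclobutane-1,2-dicarboxylate | CC([NH3+])c1ccccc1.CC([NH3+])c1ccccc1.[O-]C(=O)[C@@H]1CC[C@H]1C([O-])=O
F3 | step 5 | (1R,2R)-cyclobutane-1,2-dicarboxylic acid | OC(=O)[C@@H]1CC[C@H]1C(O)=O
F4 | step 3 | N-benzyl-1-methoxy-N-[(trimethylsilyl)methyl]methanamine (purchased) | COCN(Cc1ccccc1)C[Si](C)(C)C
F5 | step 3 | N-benzyl azomethine ylide, N-benzyl-N-methylidenemethanaminium methylide (not isolated) | C=[N+]([CH2-])Cc1ccccc1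
F6 | step 3 | racemic dimethyl trans-1-benzylpyrrolidine-3,4-dicarboxylate | COC(=O)[C@@H]1CN(Cc2ccccc2)C[C@H]1C(=O)OC.COC(=O)[C@H]1CN(Cc2ccccc2)C[C@@H]1C(=O)OC
F7 | step 3 | dimethyl (3S,4S)-1-benzylpyrrolidine-3,4-dicarboxylate | COC(=O)[C@@H]1CN(Cc2ccccc2)C[C@H]1C(=O)OC
F8 | step 8 | (1R,2R)-1,2-bis(2,2-dibromoethenyl)cyclobutane | BrC(Br)=C[C@@H]1CC[C@H]1C=C(Br)Br
F9 | step 8 | dilithium (1R,2R)-cyclobutane-1,2-diylbis(ethynide) (not isolated) | [Li]C#C[C@@H]1CC[C@H]1C#C[Li]
F10 | step 8 | bis(chlorozinc) (1R,2R)-cyclobutane-1,2-diylbis(ethynide) (not isolated) | Cl[Zn]C#C[C@@H]1CC[C@H]1C#C[Zn]Cl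
F11 | step 5 | 1-phenylethylamine (one enantiomer, purchased; amine stereochemistry not shown here or in F2) | CC(N)c1ccccc1
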